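Watch the intermediate against a clock that ticks in its own half-lives, not in hours.

| flask | substrate | reagent | temperature | remark | time |
|---|---|---|---|---|---|
| north | 66 mM (fed, over 50 h) | 1.2 equiv | −40 °C | run made earlier |  |
| maple | 33 mM (fed, over 100 h) | 1.20 equiv |  | at −40 °C throughout | 12 d |
| elm | 33 mM (fed, over 50 h) | 1.20 equiv |  | at −40 °C until 50 h, from then on at −20 °C | 3.0 d |

north run (percent of the substrate charged)

| time / h | intermediate / % | target / % |
|---|---|---|
| 1.00 | 0.8 | 0 |
| 3.00 | 4.6 | 0.2 |
| 5.00 | 7.1 | 1.2 |
| 8.00 | 9.5 | 3.9 |
| 12.0 | 15.3 | 7.0 |
| 15.0 | 17.9 | 9.7 |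

(scatter of a reading: 0.5 percentage points)

- the numbers in the tables scatter by 0.5 percentage points (one standard deviation)
- candidate steps: substrate + reagent -> intermediate + by-product; intermediate <-> target; intermediate <-> isomer of the product; substrate + by-product -> side product
- the earlier runs do not show what temperature does; that part of a forecast is a guess
- percentages count the whole charge, also what has not yet gone in

- the winner by amount of intermediate, in percent of the substrate charged; "neither" if no more than 2 percentage points parts them (maple / elm / neither)
- how much intermediate is there at the end, in percent of the substrate charged: maple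
- how much intermediate is there at the end, in percent of the substrate charged: elm

Read the tick from north between 8.00 h and 15.0 h. Target climbs from 3.9 % to 9.7 % while intermediate goes from 9.5 % to 17.9 %. The forward half-life of intermediate going to target, as north reads it, is then:

half-life = ln(2) × mean intermediate × elapsed time ÷ target gained = 11.5 h

It is a reading and carries the scatter. Now turn the settings, one after the other.

Charge: go from 66 mM to 33 mM. By hand, a first-order step keeps its tick at any dilution, so expect the same clock.

Feed: stretch it to 100 h, as maple does. Intermediate arrives later, but then maple still has a long stretch, far longer than the tick: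

ticks after the feed, maple = 16.4

Temperature: elm warms at 50 h. How much that speeds the clock is a guess, so count on the cold tick:

ticks after the feed, elm = 1.92

My count puts maple, with its stretch far longer than the tick, at the balance of this one step by its end, thermodynamic control of that step, but it gives no figure for that balance. The forecast does give figures: neither, with maple at 2.5 % (range 0 % to 10 %) and elm at 3 % (range 0 % to 12 %), on the ground that “both end near a small equilibrium residue”.

Maple ends at 29.2 % and elm at 42.7 %, so elm leads by 14 percentage points.

    substrate + reagent → intermediate + by-product (k = 21.0 M⁻¹ h⁻¹, Ea = 56.0 kJ mol⁻¹)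
    intermediate ⇌ target (K = 1.40, k = 0.0960 h⁻¹, Ea = 77.0 kJ mol⁻¹, ΔH = −43.0 kJ mol⁻¹)
    intermediate ⇌ isomer of the product (K = 2.20, k = 0.00440 h⁻¹, Ea = 81.0 kJ mol⁻¹, ΔH = −17.0 kJ mol⁻¹)
    substrate + by-product → side product (k = 0.140 M⁻¹ h⁻¹, Ea = 56.0 kJ mol⁻¹)
    (constants at −40 °C)

Maple ends with more target than elm, 41.5 % against 10.4 %. Run the tick on maple once more: at 6.00 d, 3.84 ticks past the feed, target over intermediate is 1.43, and at 12.0 d, 16.4 ticks past it, the ratio is 1.42, while isomer of the product rises from 14.8 % to 28.5 %. In elm, 1.92 cold ticks past the feed, the same ratio is 0.243, with isomer of the product at 46.1 %.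

(The runs come from a simulation for substances that don't exist.)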